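Ring B of the target (C6–C11; spiro numbering, C6 spiro, C8 CHBr, C9 CMeCl) carries its methyl-bearing carbon C9 para to the spiro carbon, so it is the "para" Diels–Alder adduct of isoprene and an exo-methylene ketone on ring A. The key step forms C6–C7 and C10–C11 at once, closes ring B and creates the quaternary spiro centre, its configuration relayed from the C4–Br centre of (R)-4-bromo-3,3-dimethyl-2-methylenecyclohexanone. That single centre comes from a catalytic enantioselective bromochlorination of prenol and a bromonium cyclization; the ring B halogens then follow by substrate control (epoxidation, diaxial bromide opening, chlorination with retention), and the ketone becomes the C1 methyl alkene.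

Key step: step 6

Remark (assumption): atom numbers are those of the spiro[5.5]undecane skeleton of the target (ring A = C1–C6, ring B = C6–C11); the chiral Schiff-base ligand of step 1 is taken to be available as the enantiomer that leads to the R bromochloride.

Step 1
Reactants: 1 prenol (3-methylbut-2-en-1-ol)
Product: 2 (2R)-2-bromo-3-chloro-3-methylbutan-1-ol
Conditions: NBS, ClTi(OiPr)3, chiral tridentate Schiff-base ligand (salicylaldimine of a 2-amino-1,1-diarylalkan-1-ol, 20 mol%), hexanes, −20 °C
Reagents that add atoms: N-bromosuccinimide, O=C1CCC(=O)N1Br; chlorotitanium triisopropoxide, CC(C)O[Ti](Cl)(OC(C)C)OC(C)C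
Why: Catalytic enantioselective bromochlorination of an allylic alcohol: the alkoxide-bound alkene is brominated on one face inside the chiral titanium Schiff-base complex and chloride is delivered to the tertiary carbon (Markovnikov, anti), so that the ligand enantiomer sets C2 as R, the only stereocentre that is made by catalysis.

Step 2
Reactants: 2 (2R)-2-bromo-3-chloro-3-methylbutan-1-ol
Product: 3 (2R)-2-bromo-3-chloro-3-methylbutyl trifluoromethanesulfonate
Conditions: Tf2O, 2,6-lutidine, CH2Cl2, −78 °C; used crude
Reagents that add atoms: trifluoromethanesulfonic anhydride, O=S(=O)(OS(=O)(=O)C(F)(F)F)C(F)(F)F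
Why: O-Sulfonylation of the primary alcohol turns C1 into an SN2 electrophile without touching the stereocentre; the triflate is kept cold and used at once so that bromine participation does not scramble it.

Step 3
Reactants: 3 (2R)-2-bromo-3-chloro-3-methylbutyl trifluoromethanesulfonate; 4 dimethyl (2-oxopropyl)phosphonate
Product: 7 dimethyl [(1Z,5R)-5-bromo-2-{[tert-butyl(dimethyl)silyl]oxy}-6-chloro-6-methylhept-1-en-1-yl]phosphonate, via phosphonate dianion 5 (not isolated), via alkylated lithium enolate 6 (not isolated)
Conditions: 4, NaH, THF, 0 °C; n-BuLi, 0 °C; 3, −78 → −40 °C; TBSOTf, −78 °C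
Reagents that add atoms: tert-butyldimethylsilyl trifluoromethanesulfonate, CC(C)(C)[Si](C)(C)OS(=O)(=O)C(F)(F)F
Why: γ-Alkylation of a β-keto phosphonate dianion (the terminal, more basic carbanion attacks the primary triflate by SN2 at low temperature) followed by O-silylation of the chelated enolate, which fixes the Z enol ether and blocks the carbonyl oxygen as a competing nucleophile.

Step 4
Reactants: 7 dimethyl [(1Z,5R)-5-bromo-2-{[tert-butyl(dimethyl)silyl]oxy}-6-chloro-6-methylhept-1-en-1-yl]phosphonate
Product: 8 dimethyl [(3R)-3-bromo-2,2-dimethyl-6-oxocyclohexyl]phosphonate (C1 epimers)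
Conditions: (CF3)2CHOH (0.02 M), 2,6-di-tert-butylpyridine (0.2 equiv), 0 °C → rt
Reagents that add atoms: none
Why: Stereospecific solvolytic bromonium cyclization: in the ionizing, weakly nucleophilic solvent the tertiary chloride leaves with anchimeric help from the vicinal bromine and the bromonium ion is opened at the tertiary carbon by the silyl enol ether carbon through a six-membered chair (6-enolendo-exo-tet, an intramolecular tert-alkylation of a silyl enol ether), so the C–Br stereocentre is carried over untouched while chloride takes the silyl group.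

Step 5
Reactants: 8 dimethyl [(3R)-3-bromo-2,2-dimethyl-6-oxocyclohexyl]phosphonate
Product: 9 (4R)-4-bromo-3,3-dimethyl-2-methylidenecyclohexan-1-one
Conditions: 37% aq. CH2O, K2CO3, THF, 0 °C → rt
Reagents that add atoms: formaldehyde, C=O
Why: Horner–Wadsworth–Emmons olefination of the α-phosphono ketone with formaldehyde places the exocyclic methylene exactly on the phosphorus-bearing carbon between the carbonyl group and the CMe2 carbon, under carbonate conditions too mild to displace the neopentyl bromide.

Step 6
Reactants: 9 (4R)-4-bromo-3,3-dimethyl-2-methylidenecyclohexan-1-one; 10 isoprene (2-methylbuta-1,3-diene)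
Product: 11 (4R,6S)-4-bromo-5,5,9-trimethylspiro[5.5]undec-8-en-1-one
Conditions: Me2AlCl (0.3 equiv), isoprene (5 equiv), CH2Cl2, −78 → −20 °C
Reagents that add atoms: none
Why: Me2AlCl binds the carbonyl oxygen of the s-cis exo-methylene enone, lowers its LUMO and lets isoprene add across the exocyclic C=CH2 bond in a concerted but asynchronous [4+2] cycloaddition. The closest known reaction type is the Lewis-acid-catalysed spiroannulating Diels–Alder reaction of 2-methylenecycloalkanones with 2-substituted butadienes. Ring B is closed by intermolecular [4+2] annulation, in which the bond from the exocyclic carbon (C11) to C1 of isoprene (C10) is formed ahead of the bond from the enone α-carbon (spiro C6) to C4 of isoprene (C7). The one new stereocentre, C6, is set by the C4 bromine: in the reacting half-chair bromine is equatorial and the axial methyl of the neighbouring CMe2 carbon covers one face, so the diene adds anti to bromine and C7 ends trans to Br. The step needs "para" regioselectivity, secured by the match of the large LUMO coefficient at the exocyclic carbon with the large HOMO coefficient at C1 of isoprene and sharpened by the Lewis acid, and facial selectivity, secured by the bromine and gem-dimethyl bias; the low temperature keeps the enone from dimerizing.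

Step 7
Reactants: 11 (4R,6S)-4-bromo-5,5,9-trimethylspiro[5.5]undec-8-en-1-one
Product: 12 (4R,6S,8R,9S)-4-bromo-8,9-epoxy-5,5,9-trimethylspiro[5.5]undecan-1-one
Conditions: mCPBA, NaHCO3, CH2Cl2, 0 °C
Reagents that add atoms: 3-chloroperoxybenzoic acid, OOC(=O)c1cccc(Cl)c1
Why: Prilezhaev epoxidation of the only C=C bond (faster than Baeyer–Villiger oxidation of the hindered ketone): ring B is a half-chair with C5 (CMe2) equatorial and the carbonyl carbon C1 axial, so the peracid attacks the face anti to C1 (cis to C5) and sets C8 and C9.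

Step 8
Reactants: 12 (4R,6S,8R,9S)-4-bromo-8,9-epoxy-5,5,9-trimethylspiro[5.5]undecan-1-one
Product: 14 (4R,6S,8R,9S)-4-bromo-8,9-epoxy-5,5,9-trimethylspiro[5.5]undec-1-en-1-yl trifluoromethanesulfonate, via potassium enolate 13 (not isolated)
Conditions: KN(SiMe3)2, THF, −78 °C; PhNTf2, −78 → −40 °C
Reagents that add atoms: N-phenylbis(trifluoromethanesulfonimide), O=S(=O)(N(c1ccccc1)S(=O)(=O)C(F)(F)F)C(F)(F)F
Why: Kinetic deprotonation can only occur at C2 because C6 is quaternary, and O-triflation of the potassium enolate gives the C1=C2 enol triflate; epoxide and neopentyl bromide are inert at −78 °C.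

Step 9
Reactants: 14 (4R,6S,8R,9S)-4-bromo-8,9-epoxy-5,5,9-trimethylspiro[5.5]undec-1-en-1-yl trifluoromethanesulfonate
Product: 15 (4R,6R,8R,9S)-4-bromo-8,9-epoxy-1,5,5,9-tetramethylspiro[5.5]undec-1-ene
Conditions: Me2Zn, Pd(PPh3)4 (5 mol%), THF, 0 → 45 °C
Reagents that add atoms: dimethylzinc, C[Zn]C
Why: Negishi cross-coupling (oxidative addition of zerovalent palladium to the alkenyl triflate, transmetalation from zinc, reductive elimination) installs the C1 methyl group with the double bond fixed at C1=C2; the unactivated secondary bromide and the epoxide do not react with the catalyst or with the weakly Lewis-acidic organozinc in THF.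

Step 10
Reactants: 15 (4R,6R,8R,9S)-4-bromo-8,9-epoxy-1,5,5,9-tetramethylspiro[5.5]undec-1-ene
Product: 16 (4R,6R,8S,9S)-4,8-dibromo-1,5,5,9-tetramethylspiro[5.5]undec-1-en-9-ol
Conditions: Li2NiBr4, THF, 0 °C → rt
Reagents that add atoms: dilithium tetrabromonickelate, [Li+].[Li+].Br[Ni-2](Br)(Br)Br
Why: SN2 opening of the trisubstituted epoxide by soft bromide at the secondary carbon C8 with inversion, along the trans-diaxial trajectory of the ring B chair (C5 equatorial, C1 axial), puts Br on the face cis to C1 and leaves the tertiary C9–O bond, hence C9, unchanged.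

Step 11
Reactants: 16 (4R,6R,8S,9S)-4,8-dibromo-1,5,5,9-tetramethylspiro[5.5]undec-1-en-9-ol
Product: 17 (4R,6R,8S,9S)-4,8-dibromo-9-chloro-1,5,5,9-tetramethylspiro[5.5]undec-1-ene (target)
Conditions: 1-chloro-N,N,2-trimethylprop-1-en-1-amine, CH2Cl2, 0 °C → rt
Reagents that add atoms: 1-chloro-N,N,2-trimethylprop-1-en-1-amine, CC(C)=C(Cl)N(C)C
Why: Neutral deoxychlorination through an O-alkyl iminium leaving group: ionization at the tertiary C9 is assisted by the antiperiplanar C8 bromine, and chloride opens the resulting bromonium ion at C9 from the face that the oxygen occupied (double inversion, net retention), giving the trans Br/Cl pair with chlorine at the tertiary carbon.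

Compound list
1 | prenol (3-methylbut-2-en-1-ol) | CC(C)=CCO | starting material
2 | (2R)-2-bromo-3-chloro-3-methylbutan-1-ol | OC[C@@H](Br)C(C)(C)Cl | intermediate
3 | (2R)-2-bromo-3-chloro-3-methylbutyl trifluoromethanesulfonate | FC(F)(F)S(=O)(=O)OC[C@@H](Br)C(C)(C)Cl | intermediate
4 | dimethyl (2-oxopropyl)phosphonate | COP(=O)(OC)CC(C)=O | starting material
5 | sodium lithium dianion of dimethyl (2-oxopropyl)phosphonate | [Na+].[Li+].COP(=O)(OC)[CH-]C(=O)[CH2-] | intermediate (not isolated)
6 | lithium (Z)-enolate of dimethyl [(5R)-5-bromo-6-chloro-6-methyl-2-oxoheptyl]phosphonate | [Li+].COP(=O)(OC)/C=C(\[O-])CC[C@@H](Br)C(C)(C)Cl | intermediate (not isolated)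
7 | dimethyl [(1Z,5R)-5-bromo-2-{[tert-butyl(dimethyl)silyl]oxy}-6-chloro-6-methylhept-1-en-1-yl]phosphonate | COP(=O)(OC)/C=C(\O[Si](C)(C)C(C)(C)C)CC[C@@H](Br)C(C)(C)Cl | intermediate
8 | dimethyl [(3R)-3-bromo-2,2-dimethyl-6-oxocyclohexyl]phosphonate (C1 epimers) | COP(=O)(OC)C1C(=O)CC[C@@H](Br)C1(C)C | intermediate
9 | (4R)-4-bromo-3,3-dimethyl-2-methylidenecyclohexan-1-one | C=C1C(=O)CC[C@@H](Br)C1(C)C | intermediate
10 | isoprene (2-methylbuta-1,3-diene) | CC(=C)C=C | starting material
11 | (4R,6S)-4-bromo-5,5,9-trimethylspiro[5.5]undec-8-en-1-one | O=C1CC[C@@H](Br)C(C)(C)[C@@]12CCC(C)=CC2 | intermediate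
12 | (4R,6S,8R,9S)-4-bromo-8,9-epoxy-5,5,9-trimethylspiro[5.5]undecan-1-one (epoxide oxygen cis to C5) | O=C1CC[C@@H](Br)C(C)(C)[C@@]12CC[C@]3(C)O[C@@H]3C2 | intermediate
13 | potassium enolate of 12 | [K+].[O-]C1=CC[C@@H](Br)C(C)(C)[C@@]12CC[C@]3(C)O[C@@H]3C2 | intermediate (not isolated)
14 | (4R,6S,8R,9S)-4-bromo-8,9-epoxy-5,5,9-trimethylspiro[5.5]undec-1-en-1-yl trifluoromethanesulfonate | FC(F)(F)S(=O)(=O)OC1=CC[C@@H](Br)C(C)(C)[C@@]12CC[C@]3(C)O[C@@H]3C2 | intermediate
15 | (4R,6R,8R,9S)-4-bromo-8,9-epoxy-1,5,5,9-tetramethylspiro[5.5]undec-1-ene | CC1=CC[C@@H](Br)C(C)(C)[C@@]12CC[C@]3(C)O[C@@H]3C2 | intermediate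
16 | (4R,6R,8S,9S)-4,8-dibromo-1,5,5,9-tetramethylspiro[5.5]undec-1-en-9-ol | CC1=CC[C@@H](Br)C(C)(C)[C@@]12CC[C@](C)(O)[C@@H](Br)C2 | intermediate
17 | (4R,6R,8S,9S)-4,8-dibromo-9-chloro-1,5,5,9-tetramethylspiro[5.5]undec-1-ene | CC1=CC[C@@H](Br)C(C)(C)[C@@]12CC[C@](C)(Cl)[C@@H](Br)C2 | target

Total step count: 11. Longest linear sequence: 11 steps (1 → 17).

Steps most likely to fail

Step 3. The strongly basic dianion may attack the β-bromo triflate by E2 elimination or at bromine instead of displacing the triflate at carbon. The fallback sets out from 3 and uses a far less basic, doubly stabilized carbanion: the sodium enolate of tert-butyl 4-(dimethoxyphosphoryl)-3-oxobutanoate (NaH, DMF, 0 °C) should alkylate at C2 to give tert-butyl (4R)-4-bromo-5-chloro-2-[(dimethoxyphosphoryl)acetyl]-5-methylhexanoate F1. CF3CO2H in CH2Cl2 and gentle warming should then remove the tert-butyl ester and CO2 to give dimethyl [(5R)-5-bromo-6-chloro-6-methyl-2-oxoheptyl]phosphonate F2, and TBSOTf/Et3N should convert this into the silyl enol ether, where the fallback comes back to the route at 7.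

Step 4. The acidic solvent may strip the silyl group before ionization, after which the free keto phosphonate could close through oxygen, or the cation could lose a proton instead of cyclizing. The fallback sets out from 3 and changes both terminator and mode of activation. The dianion of allyl acetoacetate (NaH, n-BuLi, THF, −78 °C) should give allyl (6R)-6-bromo-7-chloro-7-methyl-3-oxooctanoate F3. SnCl4 (CH2Cl2, −78 → 0 °C) should abstract the tertiary chloride and close the ring at carbon within the tin chelate of the β-keto ester, an O-alkylated enol ether reopening under these conditions, to give allyl (3R)-3-bromo-2,2-dimethyl-6-oxocyclohexane-1-carboxylate F4. Pd(PPh3)4/morpholine should free (3R)-3-bromo-2,2-dimethyl-6-oxocyclohexane-1-carboxylic acid F5, and aqueous CH2O/Et2NH should bring about a decarboxylative Mannich methylenation that comes back to the route at 9.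

Step 10. Once C1 carries its methyl group the conformational bias of ring B is weaker, so bromide may open the epoxide at the tertiary carbon C9 or react sluggishly at C8. The fallback sets out from 12 and installs both ring B halogens at the ketone stage, where the small carbonyl oxygen keeps C1 axial and the diaxial trajectory is best defined. Li2NiBr4 should give (4R,6S,8S,9S)-4,8-dibromo-9-hydroxy-5,5,9-trimethylspiro[5.5]undecan-1-one F6. 1-Chloro-N,N,2-trimethylprop-1-en-1-amine should give (4R,6S,8S,9S)-4,8-dibromo-9-chloro-5,5,9-trimethylspiro[5.5]undecan-1-one F7. KN(SiMe3)2/PhNTf2 at −78 °C should give (4R,6S,8S,9S)-4,8-dibromo-9-chloro-5,5,9-trimethylspiro[5.5]undec-1-en-1-yl trifluoromethanesulfonate F8, and Me2Zn/Pd(PPh3)4 should then give the target, so the fallback comes back to the route at 17.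

Further compounds
F1 | step 3 | tert-butyl (4R)-4-bromo-5-chloro-2-[(dimethoxyphosphoryl)acetyl]-5-methylhexanoate | COP(=O)(OC)CC(=O)C(C[C@@H](Br)C(C)(C)Cl)C(=O)OC(C)(C)C
F2 | step 3 | dimethyl [(5R)-5-bromo-6-chloro-6-methyl-2-oxoheptyl]phosphonate | COP(=O)(OC)CC(=O)CC[C@@H](Br)C(C)(C)Cl
F3 | step 4 | allyl (6R)-6-bromo-7-chloro-7-methyl-3-oxooctanoate | C=CCOC(=O)CC(=O)CC[C@@H](Br)C(C)(C)Cl
F4 | step 4 | allyl (3R)-3-bromo-2,2-dimethyl-6-oxocyclohexane-1-carboxylate | C=CCOC(=O)C1C(=O)CC[C@@H](Br)C1(C)C
F5 | step 4 | (3R)-3-bromo-2,2-dimethyl-6-oxocyclohexane-1-carboxylic acid | OC(=O)C1C(=O)CC[C@@H](Br)C1(C)C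
F6 | step 10 | (4R,6S,8S,9S)-4,8-dibromo-9-hydroxy-5,5,9-trimethylspiro[5.5]undecan-1-one | O=C1CC[C@@H](Br)C(C)(C)[C@@]12CC[C@](C)(O)[C@@H](Br)C2
F7 | step 10 | (4R,6S,8S,9S)-4,8-dibromo-9-chloro-5,5,9-trimethylspiro[5.5]undecan-1-one | O=C1CC[C@@H](Br)C(C)(C)[C@@]12CC[C@](C)(Cl)[C@@H](Br)C2
F8 | step 10 | (4R,6S,8S,9S)-4,8-dibromo-9-chloro-5,5,9-trimethylspiro[5.5]undec-1-en-1-yl trifluoromethanesulfonate | FC(F)(F)S(=O)(=O)OC1=CC[C@@H](Br)C(C)(C)[C@@]12CC[C@](C)(Cl)[C@@H](Br)C2
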